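The vessel is closed and stirred, and it holds G, X and a little E at constant volume and temperature.

| flask | G | X | E | temperature | remark | time |
|---|---|---|---|---|---|---|
| blue | 0.40 M | 0.76 M | 4 mM | 15 °C | run made earlier |  |
| violet | 0.60 M | 0.76 M | 4 mM | 32 °C | run made earlier |  |
| red | 0.80 M | 1.1 M | 4 mM | 15 °C | run made earlier |  |
| south | 0.80 M | 0.760 M | 4.0 mM | 20 °C |  | 2.0 min |
| north | 0.80 M | 0.760 M | 4.0 mM | 45 °C |  | 2.0 min |

| run | time / s | Q / % | G / % |
|---|---|---|---|
| blue | 10.0 | 0.9 | 93.0 |
| blue | 20.0 | 2.6 | 87.1 |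
| blue | 30.0 | 7.2 | 81.4 |
| blue | 50.0 | 14.2 | 70.0 |
| blue | 80.0 | 25.8 | 57.8 |
| violet | 10.0 | 7.5 | 77.4 |
| violet | 12.0 | 9.5 | 73.1 |
| violet | 15.0 | 13.8 | 67.9 |
| violet | 30.0 | 32.3 | 47.6 |
| violet | 40.0 | 41.3 | 37.1 |
| red | 10.0 | 1.0 | 93.2 |
| red | 20.0 | 4.3 | 86.5 |
| red | 30.0 | 8.5 | 80.8 |
| red | 50.0 | 17.1 | 70.7 |
| red | 80.0 | 29.9 | 57.7 |

(standard deviation of a reading: 0.3 percentage points)

- which flask leads in amount of Q, in percent of the G charged ("all alike" within 1.5 percentage points) (south / north / all alike)
- how much Q is there at the end, in percent of the G charged: south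
- how much Q is there at the end, in percent of the G charged: north



Blue and red seem to disagree with their charges. Red starts with twice the G of blue and with more X, yet at 80.0 s blue holds 57.8% of its G and red 57.7%. Logarithms clear this up. The logarithm of one over the fraction of G left, divided by the time, gives 0.00685 s⁻¹ in blue and 0.00687 s⁻¹ in red, the same figure within the scatter of the readings. A first-order loss keeps its fractions whatever the charge, and the extra X of red shows no mark in these readings.

So X does not show in the fall of G in these two runs; it is counted at Q. Taking one X per Q, Q as a fraction of the G charged cannot pass the ratio of X charged to G charged. In south and north that ratio is 95.0%; call it the X ceiling. In blue it was 190% and in red 138%, both above the whole charge of G, so those runs never met it. The reckoning here commits to one thing: Q in north stays under 95.0%.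

The forecast names north as leader, with 52% for south and 90% for north: “X is limiting, capping Q at 95%, and about 0.03 M X remains, so Q ≈ 90%”.

The flasks give 50.4% in south and 73.4% in north, so north leads.

    Q → D (k = 1.10 × 10⁻⁵ s⁻¹, Ea = 96.0 kJ mol⁻¹)
    J → L (k = 0.00130 s⁻¹, Ea = 94.0 kJ mol⁻¹)
    G + E ⇌ E + J (K = 3.10, k = 2.70 M⁻¹ s⁻¹, Ea = 57.0 kJ mol⁻¹, ΔH = −4.00 kJ mol⁻¹)
    X + E + J → E + Q (k = 13.0 M⁻² s⁻¹, Ea = 45.0 kJ mol⁻¹)
    (constants at 20 °C)

In north, while G lasted, J passed to Q and to L side by side: at 1.00 min Q stood at 69.2% and L at 20.2%, and at 2.00 min G was down to 0.50% and J to 0.650%, with 21% of X still there and Q 22 percentage points under the ceiling. In a second flask, north with 2.0 M of G, the ceiling is 38.0%; there X, the limiting reagent, fell to 0.016% of its charge, and at 2.00 min Q stood just under that ceiling, at 37.0%.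

(The earlier runs and the new flask stem from a simulated flask from invented constants.)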